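The epsilon run held 2.8 µM of impurity against 1.8 µM of free enzyme, and its product read 1.2% at 1.00 h and 0% at 4.00 h. The eta run, with 1.4 µM of impurity, reached 44.2% by 15.0 h.

| flask | substrate | free enzyme | impurity | temperature | remark | time |
|---|---|---|---|---|---|---|
| eta | 0.10 M | 1.8 µM | 1.4 µM | 25 °C | the very flask that is asked about, followed so far |  |
| epsilon | 0.10 M | 1.8 µM | 2.8 µM | 25 °C | run made earlier |  |
| flask | 0.10 M | 1.8 µM | 1.4 µM | 25 °C |  | 20 h |

| run | time / h | product / % | substrate / % |
|---|---|---|---|
| eta | 2.00 | 18.7 | 80.9 |
| eta | 6.00 | 35.6 | 63.9 |
| eta | 10.0 | 42.2 | 58.5 |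
| eta | 15.0 | 44.2 | 55.6 |
| epsilon | 1.00 | 1.2 | 99.2 |
| epsilon | 2.00 | 0.8 | 100.1 |
| epsilon | 3.00 | 0.7 | 99.6 |
| epsilon | 4.00 | 0 | 99.3 |

(standard deviation of a reading: 0.5 percentage points)

- Monday's: at 20 h raise the temperature by 15 K, then wait 20 h
- Saturday's: at 20 h add free enzyme, 100% of the amount charged, then wait 20 h
- Friday's: change nothing and wait 20 h more
- Thursday's: at 20 h take out 90% of the product then present, then wait 20 h

- what is taken out of product is counted as made
- candidate steps: free enzyme -> unfolded enzyme; substrate + free enzyme -> product + free enzyme; free enzyme + product -> spent catalyst A; free enzyme + impurity -> spent catalyst B; 2 free enzyme -> spent catalyst C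
- the earlier runs do not show what temperature does; that part of a forecast is a guess
- additions bring no volume worth counting

* product, in percent of the substrate first charged, at 20 h
* which option adds most product ("none" when 2 percentage points or less is all one gets) (Monday's / Saturday's / Friday's / Thursday's / none)
* product present, with what was taken out counted in, in percent of the substrate first charged, after Saturday's
* product present, with what was taken out counted in, in percent of the substrate first charged, after Friday's

How much enzyme works in the eta flask? The epsilon readings suggest an active-site titration: each impurity removes one free enzyme, quickly. Epsilon's impurity exceeded its enzyme, and on that reading the eta flask keeps 0.400 µM of surviving enzyme.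

How far does that dose carry? Take the loss of substrate as pseudo-first-order in [substrate], with a rate constant proportional to [free enzyme], and let [free enzyme] decay first-order. The integral then closes: the logarithm of starting over final [substrate] is proportional to the surviving enzyme. The eta reading of substrate, 55.6% at 15.0 h, gives 1.47 µM⁻¹. This is the reach, the natural logarithm of starting over final [substrate] per µM of surviving enzyme.

Which option puts new enzyme to work? Product gained 2 percentage points between 10.0 h and 15.0 h, less than the 18.7% of the first 2.00 h. Saturday's brings new enzyme, and the first charge exceeded impurity. My own reckoning, if the reach holds at that dose, takes substrate after Saturday's to 3.96%, so product to 96.0%.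

The forecast gives 44.7% at 20 h, Saturday's as best, 94% after Saturday's and 45% after Friday's. Its ground for Saturday's: “Fresh enzyme meets no free impurity”. Its figure for Saturday's lies below mine.

The flask gives 45.6% at 20 h, Saturday's as best, 84.2% after Saturday's and 46.0% after Friday's.

    free enzyme → unfolded enzyme (k = 0.0520 h⁻¹, Ea = 283 kJ mol⁻¹)
    substrate + free enzyme → product + free enzyme, rate k2*[substrate]*[free enzyme]/(1 + ([substrate]/Km2)) (0.210 M, k = 4.60 × 10⁵ L mol⁻¹ h⁻¹, Ea = 47.0 kJ mol⁻¹)
    free enzyme + product → spent catalyst A (k = 3.70 L mol⁻¹ h⁻¹, Ea = 56.0 kJ mol⁻¹)
    free enzyme + impurity → spent catalyst B (k = 16000 L mol⁻¹ s⁻¹, Ea = 37.0 kJ mol⁻¹)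
    2 free enzyme → spent catalyst C (k = 1.80 × 10⁵ L mol⁻¹ h⁻¹, Ea = 46.0 kJ mol⁻¹)
    (constants at 25 °C)

The flask's product after Saturday's stands 9.8 points below the forecast. Saturday's dose in this flask reached 0.688 µM⁻¹, about half of the eta reach. The neighbour charged with 7.2 × 10⁻⁶ M of free enzyme keeps, by the same subtraction, 5.80 µM of surviving enzyme. The eta reach puts its substrate at 0.0201%, but that neighbour holds 11.2% at 20.0 h, with product 88.8%. That neighbour's reach, taken at that time, is 0.377 µM⁻¹, and spent catalyst C holds 59.8% of its catalyst.

All runs come from a simulation with made-up constants, and the scatter is random.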